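Assumption: the SMILES has no stereocentre and its only non-aromatic C=C bonds are ring-locked. The target is therefore achiral and there is no configuration to set. Transient compound 3 is racemic, and its centre disappears in 4.

## Retrosynthetic overview
- The umbelliferone unit and both benzene rings are bought intact. The only ring built is the pyranone of the 6,7-dimethoxycoumarin, and it is built last.
- The enol ether C3=C4 comes from loss of one umbelliferone from a 3,3-bis(aryloxy)chroman-2-one, which is a ketal of the 2,3-dione. The lactone O1–C2 comes from phenol plus ethyl ester.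
- The key disconnection is C3–C4 with reversed polarity. C3 is a glyoxylate acyl anion equivalent (the enolate of ethyl bis(coumarin-7-yloxy)acetate). C4 is the methylene of the 4,5-dimethoxy o-quinone methide. Both carbons are natural acceptors.
- The acyl anion equivalent comes from 2 umbelliferone plus ethyl dichloroacetate. The o-quinone methide comes from the methiodide of the Mannich base of 3,4-dimethoxyphenol, in which CH2O supplies C4.

## Route

Step 1
Reactants: 1 umbelliferone (7-hydroxy-2H-chromen-2-one, 2.2 equiv); 2 ethyl dichloroacetate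
Product: 4 ethyl 2,2-bis[(2-oxo-2H-chromen-7-yl)oxy]acetate, via chloro ether 3 (not isolated)
Conditions: K2CO3 (2.5 equiv), KI (cat.), DMF, 80 °C
Reagents that add atoms: none
Why: Double Williamson-type SN2 displacement, in which the phenoxide of 1 displaces the first chloride of 2 and the oxygen-activated α-chloro ether 3 is displaced at once by a second phenoxide (the reaction type that turns dichloroacetates into dialkoxy- and diphenoxyacetates); the coumarin lactone tolerates anhydrous K2CO3/DMF, and the racemic centre of 3 vanishes in the symmetric acetal 4.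

Step 2
Reactants: 5 3,4-dimethoxyphenol
Product: 6 2-[(dimethylamino)methyl]-4,5-dimethoxyphenol
Conditions: 40% aq. Me2NH (1.0 equiv), 37% aq. CH2O (1.0 equiv), EtOH, 0 °C → rt
Reagents that add atoms: formaldehyde C=O; dimethylamine CNC
Why: Phenolic Mannich aminomethylation, in which the iminium ion attacks ortho to OH at C6, the only ortho site that is unhindered and also para to the 3-OMe group (C2 is flanked by OH and OMe), while one equivalent of each reagent limits bis-aminomethylation; no stereocentre is formed.

Step 3 (key step, one pot)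
Reactants: 4 ethyl 2,2-bis[(2-oxo-2H-chromen-7-yl)oxy]acetate (1.0 equiv); 6 2-[(dimethylamino)methyl]-4,5-dimethoxyphenol (1.10 equiv); 7 iodomethane (1.05 equiv)
Product: 12 daphnoretin methyl ether (6,7-dimethoxy-3-[(2-oxo-2H-chromen-7-yl)oxy]-2H-chromen-2-one), via ammonium iodide 8 (not isolated), via o-quinone methide 9 (not isolated), via Michael adduct 10 (not isolated), via ketal lactone 11 (not isolated)
Conditions: 6 + 7, DMF, rt, 2 h; solution added over 1 h to 4 + KOtBu (2.05 equiv), DMF, −20 °C → rt; AcOH (1.1 equiv), 50 °C; DBU (2 equiv), 90 °C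
Reagents that add atoms: none
Why: Proposed new method: Menshutkin quaternisation turns 6 into salt 8, whose phenoxide expels NMe3 (pushed by the para-OMe) to give o-quinone methide 9, and the potassium enolate of 4 (estimated pKa in DMSO in the low to mid 20s), in which C3 is a glyoxylate carbonyl carbon masked as its diaryl acetal and so acts as an acyl anion equivalent (the O,O-analogue of the 1,3-dithiane-2-carboxylate anion), adds Michael-fashion to the methylene of 9, joining two natural acceptor carbons (C3 and C4) in a Stetter-type 1,4-dioxygenation pattern; after buffering with AcOH the free phenol of 10 lactonises on the inductively activated, gem-disubstituted ester (Thorpe–Ingold effect), and DBU then removes a benzylic C4–H in an anti E2 loss of one umbelliferone oxide (pKa about 8) from ketal 11, so the acyl carbon is unmasked directly as the aryl enol ether, driven by formation of the conjugated coumarin; the closest known reaction types are alkylation of dialkoxyacetate or dithiane-carboxylate anions, carbanion additions to o-quinone methides made from (2-hydroxybenzyl)trimethylammonium salts, and ketal-to-enol-ether elimination; no stereocentre is formed, and any coumarin opened by alkoxide re-closes after the AcOH buffer.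

## Compound list
1 | umbelliferone (7-hydroxy-2H-chromen-2-one) | O=c1ccc2ccc(O)cc2o1 | starting material
2 | ethyl dichloroacetate | CCOC(=O)C(Cl)Cl | starting material
3 | ethyl 2-chloro-2-[(2-oxo-2H-chromen-7-yl)oxy]acetate (racemic, transient) | CCOC(=O)C(Cl)Oc1ccc2ccc(=O)oc2c1 | intermediate
4 | ethyl 2,2-bis[(2-oxo-2H-chromen-7-yl)oxy]acetate | CCOC(=O)C(Oc1ccc2ccc(=O)oc2c1)Oc1ccc2ccc(=O)oc2c1 | intermediate
5 | 3,4-dimethoxyphenol | COc1ccc(O)cc1OC | starting material
6 | 2-[(dimethylamino)methyl]-4,5-dimethoxyphenol | CN(C)Cc1cc(OC)c(OC)cc1O | intermediate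
7 | iodomethane | CI | starting material
8 | (2-hydroxy-4,5-dimethoxyphenyl)-N,N,N-trimethylmethanaminium iodide | C[N+](C)(C)Cc1cc(OC)c(OC)cc1O.[I-] | intermediate
9 | 3,4-dimethoxy-6-methylidenecyclohexa-2,4-dien-1-one (o-quinone methide) | C=C1C=C(OC)C(OC)=CC1=O | intermediate
10 | ethyl 3-(2-hydroxy-4,5-dimethoxyphenyl)-2,2-bis[(2-oxo-2H-chromen-7-yl)oxy]propanoate | CCOC(=O)C(Cc1cc(OC)c(OC)cc1O)(Oc1ccc2ccc(=O)oc2c1)Oc1ccc2ccc(=O)oc2c1 | intermediate
11 | 6,7-dimethoxy-3,3-bis[(2-oxo-2H-chromen-7-yl)oxy]-3,4-dihydro-2H-chromen-2-one | COc1cc2c(cc1OC)OC(=O)C(Oc1ccc3ccc(=O)oc3c1)(Oc1ccc3ccc(=O)oc3c1)C2 | intermediate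
12 | daphnoretin methyl ether (achiral) | COc1cc2cc(Oc3ccc4ccc(=O)oc4c3)c(=O)oc2cc1OC | target

Total step count: 3. Longest linear sequence: 2 (1 → 4 → 12, or 5 → 6 → 12).

## Steps most likely to fail

**Step 3 is the most exposed.** The enolate of 4 is hindered and may fragment or attack a coumarin. Compound 9 may oligomerise or be taken by O-nucleophiles before it is trapped. The E2 loss of aryloxide from 11 has no direct precedent.

The fallback sets out from 8 (still made from 6 and 7) and from 1, and comes back at 12. It keeps 9 as the acceptor, uses the sulfur-stabilised glyoxylate acyl anion instead, and forms the aryl enol ether bond last.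
- Commercial ethyl 1,3-dithiane-2-carboxylate (CCOC(=O)C1SCCCS1) is deprotonated with KOtBu in DMF. It traps 9 released from 8 to give ethyl 2-(2-hydroxy-4,5-dimethoxybenzyl)-1,3-dithiane-2-carboxylate F1.
- Catalytic TsOH in refluxing toluene closes it to 6,7-dimethoxyspiro[chromane-3,2'-[1,3]dithian]-2-one F2.
- MeI/CaCO3 in aqueous MeCN removes the dithiane, and the dione enolises to 3-hydroxy-6,7-dimethoxy-2H-chromen-2-one F3.
- Tf2O/pyridine gives 6,7-dimethoxy-2-oxo-2H-chromen-3-yl trifluoromethanesulfonate F4.
- Pd-catalysed C–O coupling of this vinyl triflate with 1 (Pd2(dba)3, tBuXPhos, K3PO4, toluene, 100 °C) gives 12.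

**Step 1 is second.** The first displacement on 2 is slow, and 3 can be lost to hydrolysis or to base-induced decomposition of 2.

The fallback sets out from 1 and comes back at 4. It raises the oxidation level after the first C–O bond rather than before it.
- Compound 1 with ethyl bromoacetate (K2CO3, acetone, reflux) gives ethyl 2-[(2-oxo-2H-chromen-7-yl)oxy]acetate F5.
- Wohl–Ziegler bromination of its captodative CH2 (NBS, AIBN, PhCF3, reflux) gives racemic ethyl 2-bromo-2-[(2-oxo-2H-chromen-7-yl)oxy]acetate F6.
- A second equivalent of 1 (K2CO3, MeCN, rt) displaces bromide and gives 4.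

**Step 2 is third.** Bis-aminomethylation, some attack at C2, and air oxidation of the electron-rich aminophenol are possible.

The fallback sets out from 5 and comes back at 9. It replaces aminomethylation by boron-templated ortho-hydroxymethylation.
- Compound 5 with PhB(OH)2, paraformaldehyde and catalytic propionic acid (toluene, Dean–Stark) gives 6,7-dimethoxy-2-phenyl-4H-1,3,2-benzodioxaborinine F7.
- Exchange with propane-1,3-diol frees 2-(hydroxymethyl)-4,5-dimethoxyphenol F8.
- Sodium p-toluenesulfinate in aqueous formic acid converts it into bench-stable 4,5-dimethoxy-2-[(4-methylphenyl)sulfonylmethyl]phenol F9.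
- F9 loses sulfinate with KOtBu under the conditions of step 3 and delivers 9.

## Further compounds
F1 | step 3 | ethyl 2-(2-hydroxy-4,5-dimethoxybenzyl)-1,3-dithiane-2-carboxylate | CCOC(=O)C1(Cc2cc(OC)c(OC)cc2O)SCCCS1
F2 | step 3 | 6,7-dimethoxyspiro[chromane-3,2'-[1,3]dithian]-2-one | COc1cc2c(cc1OC)OC(=O)C1(C2)SCCCS1
F3 | step 3 | 3-hydroxy-6,7-dimethoxy-2H-chromen-2-one | COc1cc2cc(O)c(=O)oc2cc1OC
F4 | step 3 | 6,7-dimethoxy-2-oxo-2H-chromen-3-yl trifluoromethanesulfonate | COc1cc2cc(OS(=O)(=O)C(F)(F)F)c(=O)oc2cc1OC
F5 | step 1 | ethyl 2-[(2-oxo-2H-chromen-7-yl)oxy]acetate | CCOC(=O)COc1ccc2ccc(=O)oc2c1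
F6 | step 1 | ethyl 2-bromo-2-[(2-oxo-2H-chromen-7-yl)oxy]acetate (racemic) | CCOC(=O)C(Br)Oc1ccc2ccc(=O)oc2c1
F7 | step 2 | 6,7-dimethoxy-2-phenyl-4H-1,3,2-benzodioxaborinine | COc1cc2COB(c3ccccc3)Oc2cc1OC
F8 | step 2 | 2-(hydroxymethyl)-4,5-dimethoxyphenol | COc1cc(CO)c(O)cc1OC
F9 | step 2 | 4,5-dimethoxy-2-[(4-methylphenyl)sulfonylmethyl]phenol | COc1cc(CS(=O)(=O)c2ccc(C)cc2)c(O)cc1OC
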